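**Plan**

- Retrosynthesis: ring C is cut at C2–C3 and at O1–C8a in one stroke. This gives veratraldehyde (C2 and O1) and the enol silane of 6-fluoro-2,3,4-trimethoxyacetophenone (C3, C4 and ring A). The ketone is then cut at C4–C4a (Friedel–Crafts), and the C–F bond goes back to an amino group.
- Enabling feature: the C4 carbonyl sits on C4a, ortho to C8a. It makes C3 an enol nucleophile and turns C8a–F into a vinylogous acyl fluoride, so the aldehyde C=O can be taken up as a two-atom unit in a formal [4+2] annulation.
- Forward order: ring A is bought complete; fluorine, the acetyl group and the enol silane are installed in turn; ring B arrives with the aldehyde and ring C is closed last.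
- Stereochemistry: C2 is set by a catalyst-controlled Si-face Mukaiyama aldol addition and is carried with retention through the ring closure, because the C2–O1 bond is never broken.

Key step: step 4

Assumption: the oxazaborolidinone from N-tosyl-(R)-tryptophan is written on the premise that it shields the Re face of the boron-bound aldehyde; this sense of induction is not certain. If a pilot aldol shows the opposite sense, the (S)-tryptophan-derived antipode is used in the same way.

**Route**

Step 1
Reactants: 1 3,4,5-trimethoxyaniline
Product: 3 5-fluoro-1,2,3-trimethoxybenzene, via arenediazonium fluoride 2 (not isolated)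
Conditions: NaNO2, HF·pyridine (70 % HF), 0 °C → rt; then hν (365 nm), rt, until N2 evolution ends
Reagents that add atoms: hydrogen fluoride (used as HF·pyridine), F
Why: Diazotisation of the amine followed by fluoro-dediazoniation of the arenediazonium ion 2 in the fluoride-rich medium (Balz–Schiemann reaction in its one-pot HF·pyridine form) should replace NH2 by F at the same carbon, with light driving loss of N2 from the donor-stabilised diazonium ion; the second nitrogen of 2 comes from nitrite and leaves as N2.

Step 2
Reactants: 3 5-fluoro-1,2,3-trimethoxybenzene
Product: 4 1-(6-fluoro-2,3,4-trimethoxyphenyl)ethan-1-one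
Conditions: Ac2O, Sc(OTf)3 (10 mol %), MeNO2, 50 °C
Reagents that add atoms: acetic anhydride, CC(=O)OC(C)=O
Why: Friedel–Crafts acylation: the two free positions of 3 are equivalent by symmetry and each is para to one methoxy group and ortho to another, so a single ketone is expected, monoacylation deactivates the ring, and a catalytic metal triflate avoids the cleavage of the ortho methyl ether that stoichiometric AlCl3 can cause.

Step 3
Reactants: 4 1-(6-fluoro-2,3,4-trimethoxyphenyl)ethan-1-one
Product: 6 trimethyl{[1-(6-fluoro-2,3,4-trimethoxyphenyl)ethenyl]oxy}silane, via lithium enolate 5 (not isolated)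
Conditions: LiN(i-Pr)2 (LDA, commercial solution), THF, −78 °C; then Me3SiCl, −78 → 0 °C; non-aqueous work-up
Reagents that add atoms: chlorotrimethylsilane, C[Si](C)(C)Cl
Why: Kinetic deprotonation of the methyl ketone and O-silylation of the lithium enolate 5 (enol silane formation) is routine, the acetyl group offers a single enolisable site, and enolate formation at −78 °C is far faster than any attack of the amide on the C–F bond.

Step 4
Reactants: 6 trimethyl{[1-(6-fluoro-2,3,4-trimethoxyphenyl)ethenyl]oxy}silane; 7 3,4-dimethoxybenzaldehyde (veratraldehyde)
Product: 10 (2S)-5,6,7,3',4'-pentamethoxyflavanone, via silyl aldol ether 8 (not isolated), via ammonium alkoxide 9 (not isolated)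
Conditions: B-n-butyl oxazaborolidinone of N-tosyl-(R)-tryptophan (20 mol %), EtCN, −78 °C (7 in slight excess); then Bu4N[Ph3SiF2] (0.4 equiv), THF, −78 → 0 °C; pH 7 buffer quench
Reagents that add atoms: none
Why: In the first stage the chiral oxazaborolidinone binds the formyl oxygen of 7 and the enol silane 6 adds through an open transition state to the exposed Si face (Mukaiyama aldol), with silyl transfer to the aldolate oxygen giving the (S)-silyl ether 8 and setting C2 under catalyst control. In the second stage fluoride from Bu4N[Ph3SiF2] removes the silyl group and the alkoxide 9 adds to C8a of ring A and expels fluoride (SNAr through a σ-adduct whose charge rests on the C4 carbonyl); the released fluoride desilylates the next molecule of 8, so the initiator is needed only in part. The closest known reaction types are the oxazaborolidinone-catalysed Mukaiyama aldol of aryl methyl ketone enol silanes with aromatic aldehydes and the closure of 2-fluoroaryl β-hydroxy ketones to chroman-4-ones by intramolecular SNAr. Ring C closes in a 6-endo-trig addition–elimination mode (the attacked C8a=C4a bond lies inside the new ring), and because the C2–O1 bond is never broken the aldol configuration is carried over with retention to (2S). The step needs facial selectivity in the aldol (catalyst), substitution at C8a–F and not at C5–OMe (fluoride is by far the better nucleofuge and C8a is the less hindered ortho carbon), and cyclisation faster than retro-aldol or E1cB loss of the oxygen; for this the alkoxide is formed only in low concentration, at low temperature, next to an ortho-acyl-activated C–F bond, and 7 is kept in slight excess so that no enol silane is left to give free enolate. Crystallisation of 10 should allow the enantiomeric purity to be raised if the aldol falls short.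

**Compound list**

1 | 3,4,5-trimethoxyaniline | COc1cc(N)cc(OC)c1OC | starting material
2 | 3,4,5-trimethoxybenzenediazonium fluoride | COc1cc([N+]#N)cc(OC)c1OC.[F-] | intermediate
3 | 5-fluoro-1,2,3-trimethoxybenzene | COc1cc(F)cc(OC)c1OC | intermediate
4 | 1-(6-fluoro-2,3,4-trimethoxyphenyl)ethan-1-one | CC(=O)c1c(F)cc(OC)c(OC)c1OC | intermediate
5 | lithium 1-(6-fluoro-2,3,4-trimethoxyphenyl)ethen-1-olate | [Li+].C=C([O-])c1c(F)cc(OC)c(OC)c1OC | intermediate
6 | trimethyl{[1-(6-fluoro-2,3,4-trimethoxyphenyl)ethenyl]oxy}silane | C=C(O[Si](C)(C)C)c1c(F)cc(OC)c(OC)c1OC | intermediate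
7 | 3,4-dimethoxybenzaldehyde (veratraldehyde) | COc1ccc(C=O)cc1OC | starting material
8 | (3S)-3-(3,4-dimethoxyphenyl)-1-(6-fluoro-2,3,4-trimethoxyphenyl)-3-(trimethylsilyloxy)propan-1-one | COc1ccc([C@@H](O[Si](C)(C)C)CC(=O)c2c(F)cc(OC)c(OC)c2OC)cc1OC | intermediate
9 | tetrabutylammonium (1S)-1-(3,4-dimethoxyphenyl)-3-(6-fluoro-2,3,4-trimethoxyphenyl)-3-oxopropan-1-olate | CCCC[N+](CCCC)(CCCC)CCCC.COc1ccc([C@@H]([O-])CC(=O)c2c(F)cc(OC)c(OC)c2OC)cc1OC | intermediate
10 | (2S)-2-(3,4-dimethoxyphenyl)-5,6,7-trimethoxy-2,3-dihydro-4H-chromen-4-one, (2S)-5,6,7,3',4'-pentamethoxyflavanone | COc1ccc([C@@H]2CC(=O)c3c(cc(OC)c(OC)c3OC)O2)cc1OC | target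

**Summary**

Total step count: 4. Longest linear sequence: 4 steps (1 → 3 → 4 → 6 → 10); 7 enters in step 4.

Steps most likely to fail:

1. Step 4. The enantiopurity set in the aldol stage may erode if the alkoxide undergoes retro-aldol and re-addition before it closes the ring. The alkoxide may also lose the oxygen by E1cB elimination, the finished ring may reopen under the basic fluoride, or the electron-rich benzylic silyl ether may ionise on the Lewis acid. The fallback sets out from 4, returns at 10, and moves the stereocontrol from the bond-forming event to a hydrogenation. The lithium enolate 5 (from 4 with LiN(SiMe3)2, THF, −78 °C) is C-acylated with 3,4-dimethoxybenzoyl chloride to 1-(3,4-dimethoxyphenyl)-3-(6-fluoro-2,3,4-trimethoxyphenyl)propane-1,3-dione F1. K2CO3 in DMF at 90 °C should close F1, by SNAr of the enol oxygen on C8a–F, to 5,6,7,3',4'-pentamethoxyflavone F2. Asymmetric hydrogenation of F2 (H2 under pressure, Ru(cod)(2-methylallyl)2, KOt-Bu, and the enantiomer of the chiral 1,3-bis[1-(1-naphthyl)ethyl]imidazolinium tetrafluoroborate that delivers the 2S configuration) sets C2 and should give (2S)-5,6,7,3',4'-pentamethoxyflavan-4-ol F3 as a mixture of C4 epimers. Base-free Dess–Martin oxidation of F3 returns to 10.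

2. Step 1. The donor-stabilised diazonium ion may lose nitrogen only slowly and may be diverted to phenol or to the reduced arene instead of capturing fluoride. The fallback sets out from 1, returns at 3, and makes the C–F bond by copper-mediated halide exchange. Diazotisation of 1 (NaNO2, aqueous H2SO4, 0 °C) gives 3,4,5-trimethoxybenzenediazonium hydrogensulfate F4, which is not isolated. Sandmeyer-type iodination with KI converts it into 5-iodo-1,2,3-trimethoxybenzene F5. Fluorination of F5 with (t-BuCN)2CuOTf and AgF in DMF at 140 °C should give 3.

3. Step 2. Acylation at the position flanked by fluorine and methoxy may be sluggish, or the Lewis acid may cleave the methyl ether next to the new carbonyl. The fallback sets out from 3, returns at 4, and replaces electrophilic substitution by directed metalation. Deprotonation of 3 with s-BuLi in THF at −78 °C, at the carbon between fluorine and methoxy, gives (6-fluoro-2,3,4-trimethoxyphenyl)lithium F6. It is kept at −78 °C to avoid loss of LiF and is quenched with N-methoxy-N-methylacetamide to give 4.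

**Further compounds**

F1 | step 4 | 1-(3,4-dimethoxyphenyl)-3-(6-fluoro-2,3,4-trimethoxyphenyl)propane-1,3-dione | COc1ccc(C(=O)CC(=O)c2c(F)cc(OC)c(OC)c2OC)cc1OC
F2 | step 4 | 5,6,7,3',4'-pentamethoxyflavone | COc1ccc(-c2cc(=O)c3c(OC)c(OC)c(OC)cc3o2)cc1OC
F3 | step 4 | (2S)-5,6,7,3',4'-pentamethoxyflavan-4-ol (C4 epimers) | COc1ccc([C@@H]2CC(O)c3c(cc(OC)c(OC)c3OC)O2)cc1OC
F4 | step 1 | 3,4,5-trimethoxybenzenediazonium hydrogensulfate | COc1cc([N+]#N)cc(OC)c1OC.OS(=O)(=O)[O-]
F5 | step 1 | 5-iodo-1,2,3-trimethoxybenzene | COc1cc(I)cc(OC)c1OC
F6 | step 2 | (6-fluoro-2,3,4-trimethoxyphenyl)lithium | [Li]c1c(F)cc(OC)c(OC)c1OC
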